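(The numbers of this flask are assumed.)

Q drains slowly into E and D, with a half-life of 8.37 min by the two forward constants, and L is spent twice: in the first step, which makes Q, and in the fourth, which takes E.

    G + L → Q + J (k1 = 0.0054 L mol⁻¹ s⁻¹)
    Q ⇌ E (K2 = 9.4, k2 = 0.0012 s⁻¹)
    Q ⇌ D (K3 = 150, k3 = 1.8 × 10⁻⁴ s⁻¹)
    L + E → L.E (k4 = 0.0049 L mol⁻¹ s⁻¹)

the same everywhere: G 0.46 M; time 50 min
- Saturday's: L 0.800 equiv
- Friday's: L 1.60 equiv
- Tuesday's: L 3.20 equiv

- which of the two there is more of at the end, Saturday's (L.E / E)
- which of the two there is more of at the end, Friday's (L.E / E)
- which of the two there is more of at the end, Tuesday's (L.E / E)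
- amount of E at the end, in percent of the G charged, Saturday's
- amount of E at the end, in percent of the G charged, Friday's
- amount of E at the end, in percent of the G charged, Tuesday's

I reckon from the forward constants and, for Friday's and Tuesday's, take the first step as finished by the end, since its time scale at the charged G, 6.71 min, is shorter than 50 min. Q then splits between E and D, and I call φ the share going to E, the forward constant to E over the sum of both forward constants:

φ = 0.870

Each G takes one L in the first step, and each E takes one more in the fourth. So I define d, the demand, as the equivalents of L that one G calls for, which is one plus φ:

d = 1.87 equiv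

Friday's and Tuesday's look alike, since both hold more L than G, but d parts them. Friday's stands below d, short by a fraction of the G charged that stays as E:

E on Friday's = 27.0%

Tuesday's stands above d, so my count leaves E at 0%. The surplus of 0.612 M of L over d on Tuesday's halves E by the fourth step alone in 3.85 min, less than 50 min. By this count the larger is L.E on Friday's and L.E on Tuesday's.

Saturday's holds less L than G, so L is the limiting reagent and my count stops. Counting the L as taken by the first step, I expect the larger on Saturday's to be E, and I commit to no number for E there.

The forecast says E, L.E and L.E, with E at 41%, 26% and 1.4% for Saturday's, Friday's and Tuesday's, on the ground that "E is then trapped by whatever L remains". It agrees with my choices and, unlike me, gives Saturday's a number.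

The flasks end with E at 39.5%, 25.4% and 1.43% for Saturday's, Friday's and Tuesday's, and the larger is E, L.E and L.E. On Friday's, 7.01% of the charged L is still free at the end. Counting the L above d as free, Tuesday's comes to 41.6% of its charge, and 43% stands free. A flask like Friday's but with 2.70 equiv of L comes to 30.7% by the same count, and it ends with 32.9% of its L free and E at 3.00%.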